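**Retrosynthetic overview**

1. Locants used throughout: five-membered ring C1 (angular Me)–C2–C3–C4 (OH, i-Pr)–C5 (H); seven-membered ring C5–C6 (O-ester)–C7–C8 (Me)=C9–C10–C1.
2. Ester ⇒ diol ⇒ C6 ketone (hydroxyl-directed reduction). The C5–H bond and the C8=C9 alkene come from two SmI2 C–O scissions of a C5–O–C9 oxygen bridge (first alpha to the C6 ketone, then vinylogous).
3. Bridged enone ⇒ intramolecular oxidopyrylium–alkene [5+2]. The ring segment C5–C6(O)–C7–C8(Me)–C9 is the carbon frame of a 5-methyl-3-oxidopyrylium (C6–O the oxide, C5 and C9 the ylide termini flanking the ring oxygen), and C1=C10 is a 1,1-disubstituted alkene hung from C5 by C4–C3–C2.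
4. Acetoxypyranone ⇒ Achmatowicz ring expansion of a 4-methylfuran-2-yl carbinol ⇒ 3-methylfuran + an alkylated chiral dioxolanone of (R)-2-hydroxy-3-methylbutanoic acid (source of C4, the only purchased stereocentre).
5. Ring order: furan → pyranone → five- and seven-membered carbocycles together → oxygen bridge excised.

Key step: step 7

Remark: 4-iodo-2-methylbut-1-ene is taken as a catalogue reagent; compounds 10–12 are carried as mixtures at the centres that become sp2 in ylide 13, so their SMILES leave those centres open.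

**Route**

Step 1
Reactants: 1 (2R)-2-hydroxy-3-methylbutanoic acid; 2 2,2-dimethylpropanal (pivalaldehyde)
Product: 3 (2R,5R)-2-tert-butyl-5-(propan-2-yl)-1,3-dioxolan-4-one (cis)
Conditions: TsOH·H2O (cat.), H2SO4 (cat.), pentane, reflux, Dean–Stark; recrystallisation
Reagents that add atoms: none
Why: Acid-catalysed acetalisation (chiral dioxolanone formation, first stage of self-regeneration of stereocentres) is reversible, so the new acetal centre should settle cis to the isopropyl group under thermodynamic control by the existing carbinol centre.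

Step 2
Reactants: 3 (2R,5R)-2-tert-butyl-5-(propan-2-yl)-1,3-dioxolan-4-one; 4 4-iodo-2-methylbut-1-ene
Product: 6 (2R,5R)-2-tert-butyl-5-(3-methylbut-3-en-1-yl)-5-(propan-2-yl)-1,3-dioxolan-4-one, via lithium enolate 5 (not isolated)
Conditions: LiN(i-Pr)2, THF, −78 °C; then 4, DMPU, −78 → −30 °C
Reagents that add atoms: none
Why: Diastereoselective enolate alkylation (self-regeneration of stereocentres): deprotonation erases the carbinol centre, the acetal centre survives, and enolate 5 attacks the primary iodide on the face opposite the tert-butyl group, so the quaternary centre (future C4) should be rebuilt with overall retention.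

Step 3
Reactants: 6 (2R,5R)-2-tert-butyl-5-(3-methylbut-3-en-1-yl)-5-(propan-2-yl)-1,3-dioxolan-4-one; 7 3-methylfuran
Product: 9 (2R)-2-hydroxy-5-methyl-1-(4-methylfuran-2-yl)-2-(propan-2-yl)hex-5-en-1-one, via (4-methylfuran-2-yl)lithium 8 (not isolated)
Conditions: 7, lithium 2,2,6,6-tetramethylpiperidide (from 2,2,6,6-tetramethylpiperidine and n-BuLi), THF, −78 → 0 °C; then 6, −78 → −20 °C; H2O
Reagents that add atoms: none
Why: Deprotonative lithiation with a bulky amide should take the less hindered alpha-proton of 3-methylfuran (remote from the methyl group), and the furyllithium adds once to the lactone carbonyl (acyl substitution of a dioxolanone), the acetal falling apart on aqueous work-up with loss of pivalaldehyde while the quaternary carbinol centre is untouched.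

Step 4
Reactants: 9 (2R)-2-hydroxy-5-methyl-1-(4-methylfuran-2-yl)-2-(propan-2-yl)hex-5-en-1-one
Product: 10 (2R)-5-methyl-1-(4-methylfuran-2-yl)-2-(propan-2-yl)hex-5-ene-1,2-diol (both epimers at the furfuryl carbinol)
Conditions: NaBH4, MeOH, 0 °C
Reagents that add atoms: none
Why: Borohydride reduction of the furyl ketone; the new furfuryl carbinol centre is left uncontrolled on purpose because it becomes an sp2 ylide terminus in step 7.

Step 5
Reactants: 10 (2R)-5-methyl-1-(4-methylfuran-2-yl)-2-(propan-2-yl)hex-5-ene-1,2-diol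
Product: 11 6-hydroxy-2-[(3R)-3-hydroxy-2,6-dimethylhept-6-en-3-yl]-5-methyl-2H-pyran-3(6H)-one (ring-centre epimers)
Conditions: VO(acac)2 (cat.), t-BuOOH, CH2Cl2, 0 °C → rt
Reagents that add atoms: tert-butyl hydroperoxide CC(C)(C)OO
Why: Achmatowicz rearrangement: the furfuryl hydroxyl delivers the vanadium peroxide to the furan, which is oxidised and ring-expanded to the 6-hydroxypyranone, so the remote 1,1-disubstituted alkene should be spared and no lasting stereocentre is set.

Step 6
Reactants: 11 6-hydroxy-2-[(3R)-3-hydroxy-2,6-dimethylhept-6-en-3-yl]-5-methyl-2H-pyran-3(6H)-one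
Product: 12 6-[(3R)-3-hydroxy-2,6-dimethylhept-6-en-3-yl]-3-methyl-5-oxo-5,6-dihydro-2H-pyran-2-yl acetate (ring-centre epimers)
Conditions: Ac2O, pyridine, DMAP (cat.), CH2Cl2, 0 °C
Reagents that add atoms: acetic anhydride CC(=O)OC(C)=O
Why: DMAP-catalysed O-acetylation of the hemiacetal hydroxyl installs the leaving group for ylide formation, the tertiary C4 hydroxyl being too hindered to react.

Step 7
Reactants: 12 6-[(3R)-3-hydroxy-2,6-dimethylhept-6-en-3-yl]-3-methyl-5-oxo-5,6-dihydro-2H-pyran-2-yl acetate
Product: 14 (3R,3aS,7S,8aR)-3-hydroxy-6,8a-dimethyl-3-(propan-2-yl)-1,2,3,7,8,8a-hexahydro-4H-3a,7-epoxyazulen-4-one (oxygen bridge C5–O–C9 anti to the angular methyl; C4 hydroxyl syn to it), via oxidopyrylium ylide 13 (not isolated)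
Conditions: Et3N, MeCN (0.01 M, slow addition of 12), 60 °C
Reagents that add atoms: none
Why: Triethylamine removes the proton alpha to the ketone of 12 and the enolate expels acetate to give the 3-oxidopyrylium 13, whose two ylide termini (the ring carbon carrying the side chain, future C5, and the unsubstituted ring carbon next to oxygen, future C9) add suprafacially across the tethered 1,1-disubstituted alkene in a concerted, asynchronous [5+2] cycloaddition, the established intramolecular oxidopyrylium–alkene reaction of acetoxypyranones carrying a pent-4-enyl-type chain next to the ketone. The seven-membered carbocycle closes by the cycloaddition itself (C5–C9 plus C10 and C1), the five-membered ring closes as the fused ring spanned by the tether C4–C3–C2, and the former ring oxygen remains as a C5–O–C9 bridge. The three-atom tether can only reach the exo position of the new two-carbon bridge, so the C1 methyl is forced endo, anti to the oxygen bridge, which fixes C1, C5 and C9 relative to one another. Their configuration relative to C4 follows from the rotamer about the C4–C5 bond: with the tether over one face of the planar ylide, one of the two remaining C4 substituents must lie beside the oxide oxygen and the other beside the ring oxygen, and the free tertiary hydroxyl should take the former place (hydrogen bond to the oxide, no allylic 1,3-strain) while the isopropyl group takes the latter, which puts OH and the C1 methyl on the same face of the new cyclopentane, as in the target. The step needs periselectivity over ylide dimerisation, secured by high dilution, the entropic advantage of the short tether and the hindered disubstituted ylide, and regioselectivity, which the tether dictates.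

Step 8
Reactants: 14 (3R,3aS,7S,8aR)-3-hydroxy-6,8a-dimethyl-3-(propan-2-yl)-1,2,3,7,8,8a-hexahydro-4H-3a,7-epoxyazulen-4-one
Product: 16 (3R,3aR,7S,8aR)-3,7-dihydroxy-6,8a-dimethyl-3-(propan-2-yl)-2,3,3a,7,8,8a-hexahydroazulen-4(1H)-one (trans ring fusion), via samarium enolate 15 (not isolated)
Conditions: SmI2 (2.2 equiv), THF/MeOH, −78 °C
Reagents that add atoms: none
Why: Reduction of an alpha-alkoxy ketone by divalent samarium: two electrons cleave the C5–O bond, which is held parallel to the enone pi system, to give enolate 15, and protonation at C5 is expected on the face just vacated by oxygen, where the samarium-bound C9 alkoxide and its methanol sit, giving the trans ring fusion, which should also be the thermodynamic one because C6 then lies cis to the hydroxyl and not to the isopropyl group on C4.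

Step 9
Reactants: 16 (3R,3aR,7S,8aR)-3,7-dihydroxy-6,8a-dimethyl-3-(propan-2-yl)-2,3,3a,7,8,8a-hexahydroazulen-4(1H)-one
Product: 17 (3R,3aR,7S,8aR)-3-hydroxy-6,8a-dimethyl-4-oxo-3-(propan-2-yl)-1,2,3,3a,4,7,8,8a-octahydroazulen-7-yl acetate
Conditions: Ac2O, pyridine, DMAP (cat.), CH2Cl2, 0 °C → rt
Reagents that add atoms: acetic anhydride CC(=O)OC(C)=O
Why: DMAP-catalysed acetylation turns the secondary allylic C9 hydroxyl into a leaving group, while the tertiary C4 hydroxyl should not react.

Step 10
Reactants: 17 (3R,3aR,7S,8aR)-3-hydroxy-6,8a-dimethyl-4-oxo-3-(propan-2-yl)-1,2,3,3a,4,7,8,8a-octahydroazulen-7-yl acetate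
Product: 19 (3R,3aR,8aR)-3-hydroxy-6,8a-dimethyl-3-(propan-2-yl)-2,3,3a,5,8,8a-hexahydroazulen-4(1H)-one, via samarium dienolate 18 (not isolated)
Conditions: SmI2 (2.5 equiv), THF/MeOH, −78 °C; pH 7 buffer at −78 °C
Reagents that add atoms: none
Why: Vinylogous reductive elimination with divalent samarium (known for gamma-acyloxy enones and enoates): two electrons expel the C9 acetate to give the linear dienolate 18, and kinetic protonation at its alpha-carbon C7 should leave the double bond at C8=C9, out of conjugation, with no stereocentre touched.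

Step 11
Reactants: 19 (3R,3aR,8aR)-3-hydroxy-6,8a-dimethyl-3-(propan-2-yl)-2,3,3a,5,8,8a-hexahydroazulen-4(1H)-one
Product: 20 (3R,3aS,4S,8aR)-6,8a-dimethyl-3-(propan-2-yl)-1,2,3,3a,4,5,8,8a-octahydroazulene-3,4-diol (jaeschkeanadiol)
Conditions: Me4NBH(OAc)3, MeCN/AcOH, −30 °C
Reagents that add atoms: none
Why: Evans–Saksena hydroxyl-directed reduction: the C4 hydroxyl exchanges onto boron and hydride is delivered within the molecule to the face of the C6 carbonyl on which that oxygen lies, which should give the 1,3-anti diol with the C6 hydroxyl cis to H5 and trans to the angular methyl.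

Step 12
Reactants: 20 (3R,3aS,4S,8aR)-6,8a-dimethyl-3-(propan-2-yl)-1,2,3,3a,4,5,8,8a-octahydroazulene-3,4-diol; 21 3,4-dimethoxybenzoyl chloride
Product: 22 (3R,3aS,4S,8aR)-3-hydroxy-6,8a-dimethyl-3-(propan-2-yl)-1,2,3,3a,4,5,8,8a-octahydroazulen-4-yl 3,4-dimethoxybenzoate (target)
Conditions: 21, Et3N, DMAP, CH2Cl2, 0 °C → rt
Reagents that add atoms: none
Why: DMAP-catalysed esterification with an acid chloride should acylate the only secondary hydroxyl, the tertiary C4 hydroxyl being too hindered to compete, and no stereocentre is affected.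

**Compound list**

1 | (2R)-2-hydroxy-3-methylbutanoic acid | CC(C)[C@@H](O)C(=O)O | starting material
2 | 2,2-dimethylpropanal (pivalaldehyde) | CC(C)(C)C=O | starting material
3 | (2R,5R)-2-tert-butyl-5-(propan-2-yl)-1,3-dioxolan-4-one | CC(C)[C@H]1O[C@@H](C(C)(C)C)OC1=O | intermediate
4 | 4-iodo-2-methylbut-1-ene | C=C(C)CCI | starting material
5 | lithium (2R)-2-tert-butyl-5-(propan-2-yl)-1,3-dioxol-4-olate (lithium enolate of 3) | CC(C)C1=C([O-])O[C@H](C(C)(C)C)O1.[Li+] | intermediate (not isolated)
6 | (2R,5R)-2-tert-butyl-5-(3-methylbut-3-en-1-yl)-5-(propan-2-yl)-1,3-dioxolan-4-one | CC(C)[C@@]1(CCC(C)=C)O[C@@H](C(C)(C)C)OC1=O | intermediate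
7 | 3-methylfuran | Cc1ccoc1 | starting material
8 | (4-methylfuran-2-yl)lithium | [Li]c1cc(C)co1 | intermediate (not isolated)
9 | (2R)-2-hydroxy-5-methyl-1-(4-methylfuran-2-yl)-2-(propan-2-yl)hex-5-en-1-one | CC(C)[C@](O)(CCC(C)=C)C(=O)c1cc(C)co1 | intermediate
10 | (2R)-5-methyl-1-(4-methylfuran-2-yl)-2-(propan-2-yl)hex-5-ene-1,2-diol (both epimers at the furfuryl carbinol) | CC(C)[C@](O)(CCC(C)=C)C(O)c1cc(C)co1 | intermediate
11 | 6-hydroxy-2-[(3R)-3-hydroxy-2,6-dimethylhept-6-en-3-yl]-5-methyl-2H-pyran-3(6H)-one (ring-centre epimers) | CC(C)[C@](O)(CCC(C)=C)C1OC(O)C(C)=CC1=O | intermediate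
12 | 6-[(3R)-3-hydroxy-2,6-dimethylhept-6-en-3-yl]-3-methyl-5-oxo-5,6-dihydro-2H-pyran-2-yl acetate (ring-centre epimers) | CC(C)[C@](O)(CCC(C)=C)C1OC(OC(C)=O)C(C)=CC1=O | intermediate
13 | 2-[(3R)-3-hydroxy-2,6-dimethylhept-6-en-3-yl]-5-methylpyrylium-3-olate (oxidopyrylium ylide) | CC(C)[C@](O)(CCC(C)=C)c1[o+]cc(C)cc1[O-] | intermediate (not isolated)
14 | (3R,3aS,7S,8aR)-3-hydroxy-6,8a-dimethyl-3-(propan-2-yl)-1,2,3,7,8,8a-hexahydro-4H-3a,7-epoxyazulen-4-one | O=C1C=C(C)[C@@H]2C[C@@]3(C)CC[C@@](O)(C(C)C)[C@]13O2 | intermediate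
15 | trivalent samarium enolate of 16 (C6–O–SmI2 enolate with C5=C6; C9–O–SmI2 alkoxide) | I[Sm](I)OC1C=C(C)[C@@H](O[Sm](I)I)C[C@@]2(C)CC[C@@](O)(C(C)C)C=12 | intermediate (not isolated)
16 | (3R,3aR,7S,8aR)-3,7-dihydroxy-6,8a-dimethyl-3-(propan-2-yl)-2,3,3a,7,8,8a-hexahydroazulen-4(1H)-one | O=C1C=C(C)[C@@H](O)C[C@@]2(C)CC[C@@](O)(C(C)C)[C@H]12 | intermediate
17 | (3R,3aR,7S,8aR)-3-hydroxy-6,8a-dimethyl-4-oxo-3-(propan-2-yl)-1,2,3,3a,4,7,8,8a-octahydroazulen-7-yl acetate | O=C1C=C(C)[C@@H](OC(C)=O)C[C@@]2(C)CC[C@@](O)(C(C)C)[C@H]12 | intermediate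
18 | trivalent samarium dienolate of 19 (C6–O–SmI2; C6=C7 and C8=C9) | I[Sm](I)OC1=CC(C)=CC[C@@]2(C)CC[C@@](O)(C(C)C)[C@H]12 | intermediate (not isolated)
19 | (3R,3aR,8aR)-3-hydroxy-6,8a-dimethyl-3-(propan-2-yl)-2,3,3a,5,8,8a-hexahydroazulen-4(1H)-one | O=C1CC(C)=CC[C@@]2(C)CC[C@@](O)(C(C)C)[C@H]12 | intermediate
20 | (3R,3aS,4S,8aR)-6,8a-dimethyl-3-(propan-2-yl)-1,2,3,3a,4,5,8,8a-octahydroazulene-3,4-diol (jaeschkeanadiol) | O[C@H]1CC(C)=CC[C@@]2(C)CC[C@@](O)(C(C)C)[C@H]12 | intermediate
21 | 3,4-dimethoxybenzoyl chloride | COc1ccc(C(=O)Cl)cc1OC | starting material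
22 | (3R,3aS,4S,8aR)-3-hydroxy-6,8a-dimethyl-3-(propan-2-yl)-1,2,3,3a,4,5,8,8a-octahydroazulen-4-yl 3,4-dimethoxybenzoate | COc1ccc(C(=O)O[C@H]2CC(C)=CC[C@@]3(C)CC[C@@](O)(C(C)C)[C@H]23)cc1OC | target

**Step count and risks**

Total steps: 12. Longest linear sequence: 12 steps (1 → 22).

Steps most likely to fail:

1. Step 7. Bimolecular dimerisation or decay of ylide 13 may outrun a cycloaddition that has to join two fully substituted carbons, and facial control may erode if the hydroxyl-to-oxide hydrogen bond does not dominate the rotamer population. The fallback replaces substrate control through the free ylide by catalyst control through a more reactive aminopyrylium. It sets out from 11: acylation with 4-(methylsulfanyl)benzoyl chloride (Et3N, DMAP, CH2Cl2) should give 6-[(3R)-3-hydroxy-2,6-dimethylhept-6-en-3-yl]-3-methyl-5-oxo-5,6-dihydro-2H-pyran-2-yl 4-(methylsulfanyl)benzoate F1. A chiral primary aminothiourea (the enantiomer matched to the C4 centre), an achiral diarylthiourea and acetic acid in toluene at 40 °C would condense with the ketone and abstract the benzoate, and the resulting aminopyrylium undergoes the same intramolecular [5+2]. Hydrolysis of the enamine on work-up returns the route at 14.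

2. Step 2. E2 loss of hydrogen iodide from the homoallylic iodide (to isoprene) and decay of the hindered, fully substituted enolate may compete with C-alkylation. The fallback uses conjugate addition and olefination in place of the substitution. It sets out from 3: enolate 5 is added at −78 °C to but-3-en-2-one (Michael addition, again anti to the tert-butyl group) to give (2R,5R)-2-tert-butyl-5-(3-oxobutyl)-5-(propan-2-yl)-1,3-dioxolan-4-one F2. Wittig methylenation of its ketone (Ph3P=CH2 from Ph3PCH3Br and KOt-Bu, THF, 0 °C; the lactone carbonyl should be inert) returns the route at 6.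

3. Step 3. Competing deprotonation of 3-methylfuran at the ring position next to the methyl group would move the future C8 methyl to C7, and addition to the neopentyl-type lactone carbonyl may be sluggish. The fallback uses sterically governed C–H borylation and a neutral acyl cross-coupling in place of deprotonation and 1,2-addition. It sets out from 6 and 7: lithium ethanethiolate (EtSH, n-BuLi, THF, 0 °C) should open 6 with loss of pivalaldehyde to S-ethyl (2R)-2-hydroxy-5-methyl-2-(propan-2-yl)hex-5-enethioate F3. Borylation of 7 with bis(pinacolato)diboron, [Ir(OMe)(cod)]2 and 4,4'-di-tert-butyl-2,2'-bipyridine at the unhindered alpha C–H should give 4,4,5,5-tetramethyl-2-(4-methylfuran-2-yl)-1,3,2-dioxaborolane F4. Liebeskind–Srogl coupling of F3 with F4 (Pd2(dba)3, tri(2-furyl)phosphine, copper thiophene-2-carboxylate, THF, 50 °C) returns the route at 9.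

**Further compounds**

F1 | step 7 | 6-[(3R)-3-hydroxy-2,6-dimethylhept-6-en-3-yl]-3-methyl-5-oxo-5,6-dihydro-2H-pyran-2-yl 4-(methylsulfanyl)benzoate | CC(C)[C@](O)(CCC(C)=C)C1OC(OC(=O)c2ccc(SC)cc2)C(C)=CC1=O
F2 | step 2 | (2R,5R)-2-tert-butyl-5-(3-oxobutyl)-5-(propan-2-yl)-1,3-dioxolan-4-one | CC(C)[C@@]1(CCC(C)=O)O[C@@H](C(C)(C)C)OC1=O
F3 | step 3 | S-ethyl (2R)-2-hydroxy-5-methyl-2-(propan-2-yl)hex-5-enethioate | CC(C)[C@](O)(CCC(C)=C)C(=O)SCC
F4 | step 3 | 4,4,5,5-tetramethyl-2-(4-methylfuran-2-yl)-1,3,2-dioxaborolane | Cc1coc(B2OC(C)(C)C(C)(C)O2)c1
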